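**Plan**

1. Retrosynthesis (drimane numbering: ring A = C1–C5/C10, ring B = C5–C10, C11 on C9, C12 on C8): cut C11–aryl (Negishi coupling) and C3–Br (SN2 from the 3α-alcohol), then join C11 and the C3 oxygen in a lactone bridge C3–O–C11(=O)–C9.
2. Cut the ring-fusion bond C5–C10 and the bond C8–C9 of this tricyclic lactone in one radical tandem. This leads back to a seven-membered unsaturated lactone (C9=C10 in the ring) whose C3 carries C4(Me2)–C5(X)–C6–C7–C8≡C12.
3. Enabling feature: C9 bears the one-carbon branch C11 next to the methylated quaternary C10, and C8 is an exocyclic methylene. As a lactone carbonyl tied to the C3 oxygen, C11 makes C9=C10 a radical acceptor held on one face, and a terminal alkyne ends as C8=C12.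
4. Forward order: aldol (C4–C5), Weinreb ketone synthesis (C2–C3), ring-closing metathesis (temporary lactone ring, C9=C10), then ring A (C5–C10) and ring B (C8–C9) together in step 9; lactone reduction, bromination and aryl coupling follow.
5. Stereochemistry: C3 from a CBS reduction; C5, C9 and C10 from the lactone tether in step 9; C3 is inverted when oxygen is exchanged for bromine.

Key step: step 9

Remark: α/β refer to the usual drawing with the C10 methyl β (target: 3β-Br, 5β-H, 9β-H); compounds 5, 6, 9 and 10 are racemic and 11–15 are carried as both configurations at C5, a centre that becomes a planar radical in step 9, so their SMILES leave it undefined.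

**Route**

Step 1
Reactants: 1 5-(trimethylsilyl)pent-4-yn-1-ol
Product: 2 5-(trimethylsilyl)pent-4-ynal
Conditions: Dess–Martin periodinane, NaHCO3, CH2Cl2, 0 °C to rt
Reagents that add atoms: none
Why: Dess–Martin oxidation of a primary alcohol should stop at the aldehyde and leave the silylalkyne untouched; no stereocenter is formed.

Step 2
Reactants: 2 5-(trimethylsilyl)pent-4-ynal; 3 N-methoxy-N,2-dimethylpropanamide
Product: 6 N-methoxy-N,2,2-trimethyl-3-(triethylsilyloxy)-7-(trimethylsilyl)hept-6-ynamide (racemic), via lithium enolate 4 (not isolated), via lithium aldolate 5 (not isolated)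
Conditions: LiN(iPr)2, THF, −78 °C (3 to 4); add 2, −78 °C; Et3SiOTf, −78 to 0 °C
Reagents that add atoms: triethylsilyl trifluoromethanesulfonate, CC[Si](CC)(CC)OS(=O)(=O)C(F)(F)F
Why: Aldol addition of the fully substituted amide enolate builds C4–C5 with the gem-dimethyl group and the aldolate is silylated in the same flask; C5 forms as a racemate, which is immaterial because this centre is erased in step 9.

Step 3
Reactants: 6 N-methoxy-N,2,2-trimethyl-3-(triethylsilyloxy)-7-(trimethylsilyl)hept-6-ynamide; 7 4-bromo-2-methylbut-1-ene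
Product: 10 2,6,6-trimethyl-7-(triethylsilyloxy)-11-(trimethylsilyl)undec-1-en-10-yn-5-one (racemic), via Grignard reagent 8 (not isolated), via magnesium hemiaminal chelate 9 (not isolated)
Conditions: Mg, THF, rt (7 to 8); add 6, 0 °C to rt; aq. NH4Cl
Reagents that add atoms: none
Why: Weinreb ketone synthesis; the chelated tetrahedral adduct prevents over-addition, so the Grignard reagent should deliver the C2–C1–C10 unit as the C3 ketone without forming a stereocenter.

Step 4
Reactants: 10 2,6,6-trimethyl-7-(triethylsilyloxy)-11-(trimethylsilyl)undec-1-en-10-yn-5-one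
Product: 11 (5R)-2,6,6-trimethyl-7-(triethylsilyloxy)-11-(trimethylsilyl)undec-1-en-10-yn-5-ol (both configurations at C7 of the chain)
Conditions: (S)-2-methyl-CBS-oxazaborolidine (0.3 equiv), catecholborane, PhMe, −78 to −40 °C
Reagents that add atoms: none
Why: Corey–Bakshi–Shibata reduction; the catalyst distinguishes the tertiary alkyl group (C4) from the CH2 chain and should give the (R)-carbinol at C3 under reagent control, while catecholborane spares the 1,1-disubstituted alkene.

Step 5
Reactants: 11 (5R)-2,6,6-trimethyl-7-(triethylsilyloxy)-11-(trimethylsilyl)undec-1-en-10-yn-5-ol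
Product: 12 (5R)-2,6,6-trimethyl-7-(triethylsilyloxy)-11-(trimethylsilyl)undec-1-en-10-yn-5-yl prop-2-enoate
Conditions: CH2=CHCOCl, iPr2NEt, DMAP (cat.), CH2Cl2, −20 to 0 °C
Reagents that add atoms: acryloyl chloride, C=CC(=O)Cl
Why: DMAP-catalysed acylation of the hindered secondary alcohol installs the acrylate that supplies C9 and C11; the C3 configuration is not touched.

Step 6
Reactants: 12 (5R)-2,6,6-trimethyl-7-(triethylsilyloxy)-11-(trimethylsilyl)undec-1-en-10-yn-5-yl prop-2-enoate
Product: 13 (7R)-4-methyl-7-[2-methyl-3-(triethylsilyloxy)-7-(trimethylsilyl)hept-6-yn-2-yl]-6,7-dihydrooxepin-2(5H)-one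
Conditions: second-generation Grubbs catalyst RuCl2(=CHPh)(PCy3)(H2IMes) (10 mol%), PhMe (2 mM), 80 °C
Reagents that add atoms: none
Why: Ring-closing metathesis between the acrylate and the 1,1-disubstituted alkene should close the seven-membered lactone with loss of ethene; the ring enforces the Z geometry of C9=C10 and the bulky silylalkyne should not engage the carbene.

Step 7
Reactants: 13 (7R)-4-methyl-7-[2-methyl-3-(triethylsilyloxy)-7-(trimethylsilyl)hept-6-yn-2-yl]-6,7-dihydrooxepin-2(5H)-one
Product: 14 (7R)-7-(3-hydroxy-2-methylhept-6-yn-2-yl)-4-methyl-6,7-dihydrooxepin-2(5H)-one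
Conditions: Bu4NF, AcOH, THF, 0 °C to rt
Reagents that add atoms: none
Why: Fluoride-mediated desilylation cleaves the silyl ether and the alkynyl–silicon bond, while acetic acid buffers the medium so that the unsaturated lactone should survive.

Step 8
Reactants: 14 (7R)-7-(3-hydroxy-2-methylhept-6-yn-2-yl)-4-methyl-6,7-dihydrooxepin-2(5H)-one
Product: 15 O-{2-methyl-2-[(7R)-4-methyl-2-oxo-2,5,6,7-tetrahydrooxepin-7-yl]hept-6-yn-3-yl} 1H-imidazole-1-carbothioate
Conditions: 1,1'-thiocarbonyldiimidazole, DMAP (cat.), ClCH2CH2Cl, 70 °C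
Reagents that add atoms: 1,1'-thiocarbonyldiimidazole, S=C(n1ccnc1)n1ccnc1
Why: Thioacylation gives the Barton–McCombie radical precursor at C5; heating and DMAP should overcome the neopentyl hindrance.

Step 9
Reactants: 15 O-{2-methyl-2-[(7R)-4-methyl-2-oxo-2,5,6,7-tetrahydrooxepin-7-yl]hept-6-yn-3-yl} 1H-imidazole-1-carbothioate
Product: 16 (3R,5S,9R,10S)-3α-hydroxy-5β,9β-drim-8(12)-en-11-oic acid 11,3-lactone (bridged tricyclic lactone)
Conditions: Bu3SnH (1.3 equiv) and AIBN (0.2 equiv) added over 12 h by syringe pump to 15 (2 mM) in PhMe, 100 °C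
Reagents that add atoms: none
Why: The tributyltin radical adds to the thiocarbonyl sulfur of 15 and the adduct fragments to the secondary C5 radical, which adds to C10 (the β-carbon of the unsaturated lactone); the α-lactone radical at C9 then adds to C8 of the alkyne and the vinyl radical takes hydrogen from Bu3SnH to leave the C8=C12 methylene. The closest known reaction type is the stannane-mediated tandem radical cyclization started by a Barton–McCombie fragmentation, with conjugate addition to an unsaturated ester followed by alkyne capture. Ring A closes 6-exo-trig through the new C5–C10 bond and ring B closes 6-exo-dig through C8–C9. C10 and C9 are set by the lactone tether, because the side chain on C3 can reach C10 only on the face syn to the C3 oxygen, which places the methyl group anti to the bridge and keeps C11 cis to C1. C5 is set by the second closure, since only the radical rotamer with C6 turned toward the lactone bridge (flanked by the sp2 C9–H and not by the C1 methylene) can reach C9, which makes H5 and the C10 methyl cis. The step needs both closures to outrun hydrogen transfer to the C5 and C9 radicals and the 1,5-hydrogen shift from C1; the polarity match between the nucleophilic alkyl radical and the lactone, together with slow stannane addition at high dilution, should secure this.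

Step 10
Reactants: 16 (3R,5S,9R,10S)-3α-hydroxy-5β,9β-drim-8(12)-en-11-oic acid 11,3-lactone
Product: 17 (3R,5S,9R,10S)-5β,9β-drim-8(12)-ene-3α,11-diol
Conditions: LiAlH4, THF, 0 °C to rt
Reagents that add atoms: none
Why: Hydride reduction of the lactone removes the tether, leaves C11 as CH2OH and frees the 3α-hydroxyl (axial once ring A relaxes to a chair) without touching a stereocenter.

Step 11
Reactants: 17 (3R,5S,9R,10S)-5β,9β-drim-8(12)-ene-3α,11-diol
Product: 18 (3R,5S,9R,10S)-11-iodo-5β,9β-drim-8(12)-en-3α-ol
Conditions: I2, PPh3, imidazole, CH2Cl2, 0 °C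
Reagents that add atoms: iodine, II
Why: Appel-type iodination should be selective for the primary C11 hydroxyl, because the axial neopentyl C3 hydroxyl is too hindered to react at 0 °C.

Step 12
Reactants: 18 (3R,5S,9R,10S)-11-iodo-5β,9β-drim-8(12)-en-3α-ol
Product: 19 (3S,5S,9R,10S)-3β-bromo-11-iodo-5β,9β-drim-8(12)-ene
Conditions: CBr4, PPh3, CH2Cl2, 0 to 40 °C
Reagents that add atoms: tetrabromomethane, BrC(Br)(Br)Br
Why: Appel reaction; the activated axial 3α-oxygen is displaced by bromide in an SN2 step from the equatorial direction, so C3 should be inverted to the 3β-bromide (S), and the step precedes aryl coupling because these reagents would attack an aldehyde.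

Step 13
Reactants: 20 4-bromo-2,5-dimethoxybenzaldehyde
Product: 21 4-bromo-2,5-dihydroxybenzaldehyde
Conditions: BBr3, CH2Cl2, −78 °C to rt; H2O
Reagents that add atoms: none
Why: Lewis acid ether cleavage with BBr3 frees both phenols so that they can be re-protected as base-labile esters.

Step 14
Reactants: 21 4-bromo-2,5-dihydroxybenzaldehyde
Product: 22 2-bromo-5-formyl-1,4-phenylene diacetate
Conditions: Ac2O, pyridine, DMAP (cat.), CH2Cl2, 0 °C
Reagents that add atoms: acetic anhydride, CC(=O)OC(C)=O
Why: O-Acetylation protects the hydroquinone against oxidation and against protonolysis of the organozinc reagent in step 15.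

Step 15
Reactants: 19 (3S,5S,9R,10S)-3β-bromo-11-iodo-5β,9β-drim-8(12)-ene; 22 2-bromo-5-formyl-1,4-phenylene diacetate
Product: 24 2-{[(3S,5S,9R,10R)-3β-bromo-5β,9β-drim-8(12)-en-11-yl]}-5-formyl-1,4-phenylene diacetate, via alkylzinc iodide 23 (not isolated)
Conditions: Zn dust, LiCl, THF, 40 °C (19 to 23); add 22, Pd(OAc)2 (5 mol%), SPhos (10 mol%), THF, 50 °C
Reagents that add atoms: none
Why: Negishi coupling; zinc should insert only into the primary carbon–iodine bond (the hindered secondary bromide is inert at this temperature) and the alkylzinc couples with the aryl bromide under palladium catalysis, which tolerates the aldehyde and the acetates and touches no stereocenter.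

Step 16
Reactants: 24 2-{[(3S,5S,9R,10R)-3β-bromo-5β,9β-drim-8(12)-en-11-yl]}-5-formyl-1,4-phenylene diacetate
Product: 25 target
Conditions: K2CO3 (cat.), MeOH (degassed), 0 °C; aq. NH4Cl
Reagents that add atoms: none
Why: Base-catalysed methanolysis of the aryl acetates releases the hydroquinone without acid, so the exocyclic alkene, the aldehyde and the secondary bromide should be preserved.

**Compound list**

1 | 5-(trimethylsilyl)pent-4-yn-1-ol | C[Si](C)(C)C#CCCCO | starting material
2 | 5-(trimethylsilyl)pent-4-ynal | C[Si](C)(C)C#CCCC=O | intermediate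
3 | N-methoxy-N,2-dimethylpropanamide | CC(C)C(=O)N(C)OC | starting material
4 | lithium enolate of 3 | CC(C)=C(O[Li])N(C)OC | intermediate
5 | lithium aldolate from 4 and 2 (racemic) | C[Si](C)(C)C#CCCC(O[Li])C(C)(C)C(=O)N(C)OC | intermediate
6 | N-methoxy-N,2,2-trimethyl-3-(triethylsilyloxy)-7-(trimethylsilyl)hept-6-ynamide (racemic) | C[Si](C)(C)C#CCCC(O[Si](CC)(CC)CC)C(C)(C)C(=O)N(C)OC | intermediate
7 | 4-bromo-2-methylbut-1-ene | C=C(C)CCBr | starting material
8 | (3-methylbut-3-en-1-yl)magnesium bromide | C=C(C)CC[Mg]Br | intermediate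
9 | bromomagnesium hemiaminal alkoxide (tetrahedral adduct of 8 and 6, racemic) | C[Si](C)(C)C#CCCC(O[Si](CC)(CC)CC)C(C)(C)C(O[Mg]Br)(CCC(C)=C)N(C)OC | intermediate
10 | 2,6,6-trimethyl-7-(triethylsilyloxy)-11-(trimethylsilyl)undec-1-en-10-yn-5-one (racemic) | C[Si](C)(C)C#CCCC(O[Si](CC)(CC)CC)C(C)(C)C(=O)CCC(C)=C | intermediate
11 | (5R)-2,6,6-trimethyl-7-(triethylsilyloxy)-11-(trimethylsilyl)undec-1-en-10-yn-5-ol | C[Si](C)(C)C#CCCC(O[Si](CC)(CC)CC)C(C)(C)[C@H](O)CCC(C)=C | intermediate
12 | (5R)-2,6,6-trimethyl-7-(triethylsilyloxy)-11-(trimethylsilyl)undec-1-en-10-yn-5-yl prop-2-enoate | C[Si](C)(C)C#CCCC(O[Si](CC)(CC)CC)C(C)(C)[C@H](OC(=O)C=C)CCC(C)=C | intermediate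
13 | (7R)-4-methyl-7-[2-methyl-3-(triethylsilyloxy)-7-(trimethylsilyl)hept-6-yn-2-yl]-6,7-dihydrooxepin-2(5H)-one | C[Si](C)(C)C#CCCC(O[Si](CC)(CC)CC)C(C)(C)[C@H]1CC/C(C)=C\C(=O)O1 | intermediate
14 | (7R)-7-(3-hydroxy-2-methylhept-6-yn-2-yl)-4-methyl-6,7-dihydrooxepin-2(5H)-one | C#CCCC(O)C(C)(C)[C@H]1CC/C(C)=C\C(=O)O1 | intermediate
15 | O-{2-methyl-2-[(7R)-4-methyl-2-oxo-2,5,6,7-tetrahydrooxepin-7-yl]hept-6-yn-3-yl} 1H-imidazole-1-carbothioate | C#CCCC(OC(=S)n1ccnc1)C(C)(C)[C@H]1CC/C(C)=C\C(=O)O1 | intermediate
16 | (3R,5S,9R,10S)-3α-hydroxy-5β,9β-drim-8(12)-en-11-oic acid 11,3-lactone | C=C1CC[C@@H]2C(C)(C)[C@H]3CC[C@]2(C)[C@@H]1C(=O)O3 | intermediate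
17 | (3R,5S,9R,10S)-5β,9β-drim-8(12)-ene-3α,11-diol | C=C1CC[C@@H]2C(C)(C)[C@H](O)CC[C@]2(C)[C@@H]1CO | intermediate
18 | (3R,5S,9R,10S)-11-iodo-5β,9β-drim-8(12)-en-3α-ol | C=C1CC[C@@H]2C(C)(C)[C@H](O)CC[C@]2(C)[C@@H]1CI | intermediate
19 | (3S,5S,9R,10S)-3β-bromo-11-iodo-5β,9β-drim-8(12)-ene | C=C1CC[C@@H]2C(C)(C)[C@@H](Br)CC[C@]2(C)[C@@H]1CI | intermediate
20 | 4-bromo-2,5-dimethoxybenzaldehyde | COc1cc(C=O)c(OC)cc1Br | starting material
21 | 4-bromo-2,5-dihydroxybenzaldehyde | Oc1cc(C=O)c(O)cc1Br | intermediate
22 | 2-bromo-5-formyl-1,4-phenylene diacetate | CC(=O)Oc1cc(C=O)c(OC(C)=O)cc1Br | intermediate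
23 | [(3S,5S,9R,10S)-3β-bromo-5β,9β-drim-8(12)-en-11-yl]zinc iodide | C=C1CC[C@@H]2C(C)(C)[C@@H](Br)CC[C@]2(C)[C@@H]1C[Zn]I | intermediate
24 | 2-{[(3S,5S,9R,10R)-3β-bromo-5β,9β-drim-8(12)-en-11-yl]}-5-formyl-1,4-phenylene diacetate | C=C1CC[C@@H]2C(C)(C)[C@@H](Br)CC[C@]2(C)[C@@H]1Cc1cc(OC(C)=O)c(C=O)cc1OC(C)=O | intermediate
25 | 4-{[(1R,4aS,6S,8aR)-6-bromo-5,5,8a-trimethyl-2-methylidenedecahydronaphthalen-1-yl]methyl}-2,5-dihydroxybenzaldehyde | C=C1CC[C@@H]2C(C)(C)[C@@H](Br)CC[C@]2(C)[C@@H]1Cc1cc(O)c(C=O)cc1O | target

**Step count and risks**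

Total steps: 16. Longest linear sequence: 14 (steps 1–12, 15, 16); steps 13 and 14 prepare the aryl fragment.

Most likely to fail:

Step 9 (tandem radical closure). The process at risk is hydrogen transfer overtaking ring closure: the C5 radical may be reduced by the stannane or may take a hydrogen from C1 (1,5-shift) before ring A closes, or the C9 radical may be reduced before it reaches the alkyne. The fallback sets out from 15 and returns at 16; it generates the radical without a stoichiometric hydrogen donor and closes the two rings in separate operations. Thermolysis of 15 (Chugaev-type syn elimination, PhMe, 160 °C) should give the (E)-alkene lactone F1. Hydrogen-atom transfer from an iron hydride (Fe(acac)3, PhSiH3, EtOH, 60 °C) to C6 of F1 produces the same C5 radical; it closes ring A by conjugate addition to C10 and the resulting radical is reduced and protonated, giving the bridged bicyclic lactone F2. Enolization and silylation (LiN(SiMe3)2, t-BuMe2SiCl, THF, −78 °C) give its tert-butyldimethylsilyl ketene acetal F3, and a gold-catalysed 6-exo-dig carbocyclization onto the alkyne (AuCl(PPh3), AgBF4, CH2Cl2–MeOH, rt) closes ring B to give 16.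

Step 12 (exchange of the C3 oxygen for bromine). The process at risk is ionization or elimination of the phosphorus-activated neopentyl alcohol (methyl shift, ring contraction, alkene formation) instead of SN2 displacement. The fallback sets out from 18 and returns at 19; it separates activation from displacement and avoids any phosphonium species. The alcohol is converted into the isolable imidazole-1-sulfonate F4 (NaH, N,N'-sulfonyldiimidazole, THF, 0 °C), and this ester is displaced by a non-coordinated bromide (Bu4NBr, PhMe, 60 °C) with inversion to give 19.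

Step 6 (ring-closing metathesis). The process at risk is slow turnover at the 1,1-disubstituted alkene, with oligomerization instead of closure of a seven-membered ring bearing a trisubstituted double bond. The fallback sets out from 11 and returns at 13; it forms C9=C10 by an intramolecular Horner–Wadsworth–Emmons reaction. Alcohol 11 is esterified with diethylphosphonoacetic acid (DCC, DMAP, CH2Cl2) to the phosphonoacetate F5. The 1,1-disubstituted alkene is cleaved (OsO4 cat., NaIO4, 2,6-lutidine, dioxane–H2O; Lemieux–Johnson oxidation) to the methyl ketone F6. Treatment with LiCl and iPr2NEt in MeCN at high dilution should close lactone 13, the ring again enforcing the Z geometry.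

**Further compounds**

F1 | step 9 | (7R)-4-methyl-7-[(3E)-2-methylhept-3-en-6-yn-2-yl]-6,7-dihydrooxepin-2(5H)-one | C#CC/C=C/C(C)(C)[C@H]1CC/C(C)=C\C(=O)O1
F2 | step 9 | 6-(but-3-yn-1-yl)-5,7,7-trimethyl-2-oxabicyclo[3.2.2]nonan-3-one (ring A bridged by the C3–O–C11 lactone, butynyl chain on C5 syn to the lactone bridge) | C#CCC[C@@H]1C(C)(C)[C@H]2CC[C@]1(C)CC(=O)O2
F3 | step 9 | tert-butyldimethylsilyl ketene acetal of F2 | C#CCC[C@@H]1C(C)(C)[C@H]2CC[C@]1(C)C=C(O[Si](C)(C)C(C)(C)C)O2
F4 | step 12 | (3R,5S,9R,10S)-11-iodo-5β,9β-drim-8(12)-en-3α-yl 1H-imidazole-1-sulfonate | C=C1CC[C@@H]2C(C)(C)[C@H](OS(=O)(=O)n3ccnc3)CC[C@]2(C)[C@@H]1CI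
F5 | step 6 | (5R)-2,6,6-trimethyl-7-(triethylsilyloxy)-11-(trimethylsilyl)undec-1-en-10-yn-5-yl (diethoxyphosphoryl)acetate | C[Si](C)(C)C#CCCC(O[Si](CC)(CC)CC)C(C)(C)[C@H](OC(=O)CP(=O)(OCC)OCC)CCC(C)=C
F6 | step 6 | (5R)-6,6-dimethyl-2-oxo-7-(triethylsilyloxy)-11-(trimethylsilyl)undec-10-yn-5-yl (diethoxyphosphoryl)acetate | C[Si](C)(C)C#CCCC(O[Si](CC)(CC)CC)C(C)(C)[C@H](OC(=O)CP(=O)(OCC)OCC)CCC(C)=O
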